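The runs are simulated for an exercise, and the scatter is random.

Count the incoming ligand first: the ash flask holds 0.15 M of it, less than the 0.200 M a double exchange of its starting complex takes, so it is the limiting reagent.

| setting | ash | maple | flask |
|---|---|---|---|
| starting complex | 0.10 M | 0.10 M | 0.10 M |
| incoming ligand | 0.15 M | 0.22 M | 0.150 M |
| remark | the very flask that is asked about, followed so far | run made earlier |  |
| time |  |  | 30 min |

| run | time / min | complex with one exchanged / % | complex with two exchanged / % |
|---|---|---|---|
| ash | 1.50 | 38.2 | 3.0 |
| ash | 2.00 | 44.1 | 6.0 |
| ash | 3.00 | 51.4 | 9.4 |
| ash | 4.00 | 54.5 | 10.6 |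
| ash | 6.00 | 54.1 | 15.7 |
| maple | 1.50 | 47.8 | 5.6 |
| maple | 3.00 | 60.4 | 15.2 |
| maple | 6.00 | 56.5 | 30.2 |
| maple | 15.0 | 36.7 | 56.2 |
| maple | 30.0 | 21.7 | 76.1 |

(readings scatter by 1 percentage point)

- a reading or a percentage of complex with two exchanged counts all its forms, free or not

1. the moment within 30 min at which there is most complex with one exchanged
2. the amount of complex with one exchanged, in percent of the starting complex charged, at that time
3. the first time at which complex with one exchanged reaches 39 %, in the same percent, in min

I kept a ledger of that ligand. A complex with one exchanged had taken one ligand, a complex with two exchanged had taken two, and the rest was free. At 6.00 min the ash run put 0.0541 M in the first entry and 0.0314 M in the second. So 0.0645 M stood free.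

I took the second exchange as first order in [complex with one exchanged] and in [incoming ligand]. The maple ledger showed free ligand falling from 0.103 M at 6.00 min to 0.0709 M at 15.0 min. From those readings I got 0.713 /M/min as the second-step constant: the rise of [complex with two exchanged] per minute over mean [complex with one exchanged] times mean [incoming ligand].

At the free ligand of the ash flask, this gave a pseudo-first-order half-life, ln(2) over constant times [incoming ligand], of 15.1 min. That was longer than the 2.00 min between the last ash readings, so I committed to a flat top near 54.5 %, around 6.00 min.

The forecast gave 5 min, 55.2 % and 1.56 min, and said “The peak is therefore flat”.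

The ash flask gave its most complex with one exchanged at 6.35 min, namely 56.3 %, and reached the level asked at 1.49 min.

    complex with one exchanged + incoming ligand → leaving ligand + complex with two exchanged (k = 0.0125 /M/s)
    starting complex + incoming ligand → leaving ligand + complex with one exchanged (k = 0.0530 /M/s)
    crystals ⇌ complex with two exchanged, rate k3*(cs3 - [complex with two exchanged]) while solid is left; crystals form when [complex with two exchanged] > cs3 (solubility = 39.0 mM, k = 1.82 /s)
    starting complex ⇌ dormant form (K = 0.810, k = 0.00150 /s)

At 12.7 min the ash flask still held 53.0 %. Its ledger at the best time left 0.0588 M free, and 0.713 /M/min made that a half-life of 16.6 min. The neighbour charged with 0.38 M of incoming ligand closed its ledger with 0.183 M free. At that free ligand my reading of 0.713 /M/min made the half-life 5.31 min, shorter than the time allowed, and in that neighbour 1.88 % of complex with one exchanged stood at 30.0 min.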